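The numbers in the tables are calculated for an exercise, noise included.

The ratio I started from was the green run's late rate of target over its first: 0.0297 min⁻¹ of the charge against 0.221 min⁻¹, a fall by a factor of 7.44.

| flask | substrate | coupling partner | catalyst | remark | time |
|---|---|---|---|---|---|
| green | 31 mM | 55.8 mM | 0.77 mM | run made earlier |  |
| grey | 31 mM | 55.8 mM | 1.2 mM | run made earlier |  |
| east | 31 mM | 55.8 mM (fed, over 5.0 min) | 0.77 mM | all else is in the flask from the start; the feed brings no volume worth counting | 8.0 min |
| south-west | 31 mM | 55.8 mM (in portions, 3, over 5.0 min) | 0.77 mM | first portion at the start, last at 5.0 min | 8.0 min |
| north | 31 mM (fed, over 5.0 min) | 55.8 mM | 0.77 mM | all else is in the flask from the start; the feed brings no volume worth counting | 8.0 min |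
| north-east | 31 mM | 55.8 mM | 0.77 mM | everything together at the start | 8.0 min |

- green (time / min: target / %): 0.417: 9.2; 0.833: 15.0; 2.00: 27.0; 5.00: 35.9
- grey (time / s: target / %): 10.0: 5.1; 20.0: 12.4; 50.0: 23.0

(scatter of a reading: 0.5 percentage points)

1. which flask leads in amount of target, in percent of the substrate charged ("all alike" within 1.5 percentage points) (east / south-west / north / north-east / all alike)
2. how much target is there at the end, in percent of the substrate charged: east
3. how much target is there at the end, in percent of the substrate charged: south-west
4. how much target is there at the end, in percent of the substrate charged: north
5. how much target is there at the end, in percent of the substrate charged: north-east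



1. What I read. Grey's early rate was 1.69 times green's for 1.56 times the catalyst, so I took the rate of target as proportional to [catalyst]. In the green run, target had used at most 19.9% of the coupling partner by the last reading, so the partner could not account for the fall.

2. My assumption. I took the rate of target as proportional to [substrate] too. That left 13.4% of the substrate at 3.50 min, with target near 27.0% to 35.9%. I therefore supposed a hidden loss of substrate, second order in [substrate], with a guessed order. Its constant, per unit of charge, came to 1.84 min⁻¹.

3. The crossing. The crossing concentration, the [substrate] at which hidden loss and coupling run equally fast at full partner and recipe catalyst, came out in my estimate at 3.72 mM. On my assumed rates it moves in proportion to [coupling partner] × [catalyst]. [Substrate] over this crossing is my selectivity factor.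

4. The first instants. North-east began at 8.34 times the crossing, so the loss led from the start. East had the same [substrate] with almost no partner, which put its crossing near zero. South-west began with a crossing of 1.24 mM.

5. The middle. In north, the feed of 0.200 min⁻¹ of the charge could be balanced by the loss at about 10.2 mM, so [substrate] stayed below the batch start.

6. The end. In the batch flask, the substrate left at the crossing was 12.0% of the charge, so the late stretch could add little. I expected north first, then north-east, south-west and east.

The forecast named north-east as leader, with 34% for east, 36% for south-west, 33% for north and 39% for north-east. It said: “Feeding lowers the early rate, but self-limiting inhibition shrinks the penalty.” My order differs from it.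

The flasks gave 19.7% for east, 23.2% for south-west, 56.9% for north and 38.2% for north-east, so north led.

    2 substrate → self-condensation product (k = 0.410 L mol⁻¹ s⁻¹)
    substrate + coupling partner + catalyst → target + catalyst, rate k2*[substrate]*[coupling partner]*[catalyst]/(1 + ([substrate]/sat2)) (14.0 mM, k = 290 L² mol⁻² s⁻¹)

In east at 0.438 min, the steady feed had delivered 8.75% of the partner, and self-condensation was using substrate 33 times as fast as coupling. A neighbour of east had 0.19 mM of catalyst, about a quarter of the recipe's. My estimate of the crossing at full partner, 3.72 mM, scales with that proportion to 0.918 mM, a figure from my assumed rates and not the crossing of the equations above. That neighbour ended with 87.5% as self-condensation product and 8.27% as target, against 19.7% in east.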